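**Retrosynthetic overview**

- Labels: C1 is the lactone carbonyl of the butenolide (ring A), C2 carries a methyl, C4 is the ring carbon on oxygen, C5 the exocyclic CH, C6 the CH(CH3) stereocentre, C8=C9–C10(CH3)=C11 the diene, C13 is attached to the 2,4-disubstituted furan (ring B), which carries the 3-furylmethyl group (ring C). The plan rests on the E geometry of C4=C5: the ring oxygen and C6 are trans, which is the pattern left by anti addition of a carboxylate oxygen and a carbon group across a terminal alkyne.
- C9–C10 is cut last (Negishi coupling of an (E)-alkenyl iodide with the alkenylzirconium from a methyl alkyne), and C8=C9 before it (Takai iodo-olefination of a C8 aldehyde).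
- The C8 aldehyde comes in one step from (Z)-2-methylpent-2-en-4-ynoic acid and (E)-but-2-enal: palladium-catalysed lactonisation forms O–C4 and closes ring A, the only ring built in the route, and the alkenylpalladium then adds to the enal, forming C5–C6 and setting C6.
- The enynoic acid comes from prop-2-yn-1-ol (carbomagnesiation–iodination, Sonogashira coupling, oxidation, desilylation). Rings B and C are bought as 4-bromofuran-2-carbaldehyde and 3-bromofuran, joined through a carbinol that is reduced to CH2, and the pent-3-ynyl chain is attached by Negishi coupling.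

Key step: step 6

Assumption: the sense of induction of the pyridine–oxazoline in step 6 cannot be derived from precedent; the (S)-tert-butyl ligand is written, and its mirror image is used instead if it turns out to favour the (3R)-aldehyde.

**Route**

Step 1
Reactants: 1 prop-2-yn-1-ol
Product: 3 (Z)-3-iodo-2-methylprop-2-en-1-ol, via 4-methyl-2,5-dihydro-1,2-oxamagnesole 2 (not isolated)
Conditions: MeMgBr (2.5 equiv), CuI (10 mol %), THF, −10 °C to rt; then I2, −10 °C; aq. NH4Cl
Reagents that add atoms: methylmagnesium bromide, C[Mg]Br; iodine, II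
Why: CuI-catalysed anti carbomagnesiation of the propargylic alkoxide puts the methyl on C2 and magnesium on C3 cis to the CH2O group in a five-membered chelate, and iodinolysis of the C–Mg bond with retention gives the Z iodide.

Step 2
Reactants: 3 (Z)-3-iodo-2-methylprop-2-en-1-ol; 4 ethynyltrimethylsilane
Product: 5 (Z)-2-methyl-5-(trimethylsilyl)pent-2-en-4-yn-1-ol
Conditions: PdCl2(PPh3)2 (2 mol %), CuI (4 mol %), Et3N, THF, rt
Reagents that add atoms: none
Why: Sonogashira coupling of an alkenyl iodide proceeds with retention of the Z geometry and tolerates the free alcohol.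

Step 3
Reactants: 5 (Z)-2-methyl-5-(trimethylsilyl)pent-2-en-4-yn-1-ol
Product: 6 (Z)-2-methyl-5-(trimethylsilyl)pent-2-en-4-ynal
Conditions: TEMPO (10 mol %), PhI(OAc)2 (1.1 equiv), CH2Cl2, rt
Reagents that add atoms: none
Why: The TEMPO/PhI(OAc)2 oxidation of an allylic alcohol stops at the aldehyde and is mild enough to leave the Z enal unisomerised.

Step 4
Reactants: 6 (Z)-2-methyl-5-(trimethylsilyl)pent-2-en-4-ynal
Product: 7 (Z)-2-methyl-5-(trimethylsilyl)pent-2-en-4-ynoic acid
Conditions: NaClO2, NaH2PO4, 2-methylbut-2-ene, t-BuOH/H2O, 0 °C to rt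
Reagents that add atoms: sodium chlorite, [Na+].[O-]Cl=O
Why: The Pinnick oxidation converts the enal into the acid without touching the alkene geometry or the silylalkyne, the hypochlorous acid being trapped by 2-methylbut-2-ene.

Step 5
Reactants: 7 (Z)-2-methyl-5-(trimethylsilyl)pent-2-en-4-ynoic acid
Product: 8 (Z)-2-methylpent-2-en-4-ynoic acid
Conditions: K2CO3 (2.5 equiv), MeOH, rt; then cold dilute HCl to pH 2, extraction, used at once
Reagents that add atoms: none
Why: Base-mediated methanolysis of the C(sp)–Si bond is fast at rt, whereas the carboxylate does not add to the unactivated alkyne without a metal, so the Z acid should be kept intact.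

Step 6
Reactants: 8 (Z)-2-methylpent-2-en-4-ynoic acid; 9 (E)-but-2-enal
Product: 10 (3S)-3-methyl-4-[(2E)-4-methyl-5-oxofuran-2(5H)-ylidene]butanal
Conditions: Pd(OAc)2 (10 mol %), (S)-4-tert-butyl-2-(pyridin-2-yl)-4,5-dihydrooxazole (12 mol %), 9 (5 equiv), AcOH (1 equiv), ClCH2CH2Cl, 25 °C, slow addition of 8
Reagents that add atoms: none
Why: Proposed new method: the cationic (pyridine–oxazoline)Pd(OAc) fragment of divalent palladium binds the terminal alkyne of 8, the cis carboxylate attacks C4 from the face opposite the metal, the enal 9 then coordinates and inserts syn into the alkenyl–palladium bond (C5 to the β-carbon), and the palladium enolate is protonated by the acetic acid released in the first event, so the catalyst returns without a change of oxidation state. The closest known reaction type is the Pd(OAc)2/LiBr-catalysed lactonisation of alkynoic acids with conjugate addition to acrolein or vinyl ketones, which is racemic and limited to β-unsubstituted acceptors, together with enantioselective conjugate additions of organopalladium species under pyridine–oxazoline ligands. Ring A closes 5-exo-dig, which the Z geometry of 8 preorganises and which should be preferred over 6-endo pyranone formation because the activated terminal alkyne carries its positive charge on the internal carbon. The C6 stereocentre (S) is set in the insertion by the ligand, whose tert-butyl group should leave only one face of the s-trans enal open to the alkenyl group cis to it on the metal. The E alkene follows from the mechanism and not from an equilibrium, since anti oxypalladation places palladium trans to the ring oxygen and insertion retains that geometry at C5. The step needs insertion to outrun protonolysis of the alkenylpalladium, for which 9 is used in excess and 8 is added slowly, and it needs protonolysis of the enolate to outrun β-hydride elimination, for which the chelating nitrogen ligand is used in place of excess bromide, because free bromide would displace the chiral ligand and give racemic product.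

Step 7
Reactants: 10 (3S)-3-methyl-4-[(2E)-4-methyl-5-oxofuran-2(5H)-ylidene]butanal
Product: 11 (5E)-5-[(2S,4E)-5-iodo-2-methylpent-4-en-1-ylidene]-3-methylfuran-2(5H)-one
Conditions: CrCl2 (6 equiv), CHI3 (2 equiv), THF/1,4-dioxane (1:6), 0 °C to rt
Reagents that add atoms: iodoform, IC(I)I
Why: In the Takai iodo-olefination the geminal dichromium reagent adds to the aldehyde and eliminates to the E alkenyl iodide under non-basic conditions that should leave the base-sensitive C6–H and the lactone untouched.

Step 8
Reactants: 12 pent-3-yn-1-ol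
Product: 13 5-iodopent-2-yne
Conditions: PPh3, I2, imidazole, CH2Cl2, 0 °C to rt
Reagents that add atoms: iodine, II
Why: The Appel-type iodination replaces the primary hydroxyl by SN2 displacement of the oxyphosphonium group and does not affect the internal alkyne.

Step 9
Reactants: 14 3-bromofuran; 15 4-bromofuran-2-carbaldehyde
Product: 17 (4-bromofuran-2-yl)(furan-3-yl)methanol (racemic), via furan-3-yllithium 16 (not isolated)
Conditions: n-BuLi, THF, −78 °C; then 15, −78 °C; aq. NH4Cl
Reagents that add atoms: none
Why: Bromine–lithium exchange at −78 °C gives the 3-lithiofuran, which adds to the aldehyde much faster than it exchanges with the ring bromide of 15, and the carbinol stereocentre is of no consequence because it is removed in step 10.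

Step 10
Reactants: 17 (4-bromofuran-2-yl)(furan-3-yl)methanol
Product: 18 4-bromo-2-(furan-3-ylmethyl)furan
Conditions: Et3SiH (3 equiv), CF3CO2H (3 equiv), CH2Cl2, −40 to 0 °C
Reagents that add atoms: none
Why: In this ionic hydrogenation the acid ionises the doubly furyl-stabilised carbinol and the silane, present in excess from the start, should trap the cation as the CH2 compound before it can alkylate another furan.

Step 11
Reactants: 13 5-iodopent-2-yne; 18 4-bromo-2-(furan-3-ylmethyl)furan
Product: 20 2-(furan-3-ylmethyl)-4-(pent-3-yn-1-yl)furan, via iodo(pent-3-yn-1-yl)zinc 19 (not isolated)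
Conditions: Zn dust, LiCl, THF, 40 °C; then 18, Pd(OAc)2 (2 mol %), SPhos (4 mol %), THF, 50 °C
Reagents that add atoms: none
Why: Zinc insertion into the primary iodide gives an alkylzinc that tolerates the internal alkyne, and the Negishi sp3–sp2 coupling under a bulky biarylphosphine engages the furyl C–Br bond without isomerisation of the alkyl group.

Step 12
Reactants: 20 2-(furan-3-ylmethyl)-4-(pent-3-yn-1-yl)furan; 11 (5E)-5-[(2S,4E)-5-iodo-2-methylpent-4-en-1-ylidene]-3-methylfuran-2(5H)-one
Product: 23 (5E)-5-[(2S,4E,6E)-9-[5-(furan-3-ylmethyl)furan-3-yl]-2,6-dimethylnona-4,6-dien-1-ylidene]-3-methylfuran-2(5H)-one, via (E)-alkenylzirconocene chloride 21 (not isolated), via (E)-alkenylzinc chloride 22 (not isolated)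
Conditions: 20 (1.4 equiv), Cp2Zr(H)Cl (slight excess over 20), THF, 50 °C; ZnCl2, THF, 0 °C; then 11, Pd(PPh3)4 (5 mol %), rt
Reagents that add atoms: none
Why: Syn hydrozirconation of the methyl alkyne, equilibrated by the small excess of Cp2Zr(H)Cl to the isomer with zirconium on the methyl-bearing carbon, followed by transmetalation to zinc and Negishi coupling with retention on both partners, should give the 8E,10E diene under base-free conditions that preserve C6.

**Compound list**

1 | prop-2-yn-1-ol | C#CCO | starting material
2 | 4-methyl-2,5-dihydro-1,2-oxamagnesole | CC1=C[Mg]OC1 | intermediate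
3 | (Z)-3-iodo-2-methylprop-2-en-1-ol | OC/C(C)=C\I | intermediate
4 | ethynyltrimethylsilane | C#C[Si](C)(C)C | starting material
5 | (Z)-2-methyl-5-(trimethylsilyl)pent-2-en-4-yn-1-ol | OC/C(C)=C\C#C[Si](C)(C)C | intermediate
6 | (Z)-2-methyl-5-(trimethylsilyl)pent-2-en-4-ynal | O=C/C(C)=C\C#C[Si](C)(C)C | intermediate
7 | (Z)-2-methyl-5-(trimethylsilyl)pent-2-en-4-ynoic acid | OC(=O)/C(C)=C\C#C[Si](C)(C)C | intermediate
8 | (Z)-2-methylpent-2-en-4-ynoic acid | OC(=O)/C(C)=C\C#C | intermediate
9 | (E)-but-2-enal | C/C=C/C=O | starting material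
10 | (3S)-3-methyl-4-[(2E)-4-methyl-5-oxofuran-2(5H)-ylidene]butanal | CC1=C/C(=C\[C@@H](C)CC=O)OC1=O | intermediate
11 | (5E)-5-[(2S,4E)-5-iodo-2-methylpent-4-en-1-ylidene]-3-methylfuran-2(5H)-one | CC1=C/C(=C\[C@@H](C)C/C=C/I)OC1=O | intermediate
12 | pent-3-yn-1-ol | CC#CCCO | starting material
13 | 5-iodopent-2-yne | CC#CCCI | intermediate
14 | 3-bromofuran | Brc1ccoc1 | starting material
15 | 4-bromofuran-2-carbaldehyde | O=Cc1cc(Br)co1 | starting material
16 | furan-3-yllithium | [Li]c1ccoc1 | intermediate
17 | (4-bromofuran-2-yl)(furan-3-yl)methanol (racemic) | OC(c1ccoc1)c1cc(Br)co1 | intermediate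
18 | 4-bromo-2-(furan-3-ylmethyl)furan | Brc1coc(Cc2ccoc2)c1 | intermediate
19 | iodo(pent-3-yn-1-yl)zinc | CC#CCC[Zn]I | intermediate
20 | 2-(furan-3-ylmethyl)-4-(pent-3-yn-1-yl)furan | CC#CCCc1coc(Cc2ccoc2)c1 | intermediate
21 | chlorobis(cyclopentadienyl)[(2E)-5-[5-(furan-3-ylmethyl)furan-3-yl]pent-2-en-2-yl]zirconium | C/C(=C\CCc1coc(Cc2ccoc2)c1)[Zr](Cl)(C1C=CC=C1)C1C=CC=C1 | intermediate
22 | chloro[(2E)-5-[5-(furan-3-ylmethyl)furan-3-yl]pent-2-en-2-yl]zinc | C/C(=C\CCc1coc(Cc2ccoc2)c1)[Zn]Cl | intermediate
23 | (5E)-5-[(2S,4E,6E)-9-[5-(furan-3-ylmethyl)furan-3-yl]-2,6-dimethylnona-4,6-dien-1-ylidene]-3-methylfuran-2(5H)-one | CC1=C/C(=C\[C@@H](C)C/C=C/C(C)=C/CCc2coc(Cc3ccoc3)c2)OC1=O | target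

**Summary**

Total step count: 12. Longest linear sequence: 8 steps (steps 1 to 7, then step 12).

Steps most likely to fail:

1. Step 6. Insertion of the β-methyl enal into the alkenyl–palladium bond should be slower than with acrolein, so protonolysis to the 5-methylene butenolide, β-hydride elimination with loss of the catalyst as zerovalent palladium, or oligomerisation of the terminal alkyne may take over. The ligand may also discriminate poorly between the two enal faces. The fallback sets out from 8 and 9 and comes back at 10; it forms C5–C6 by cross-coupling and obtains the enantiomer by resolution. Iodolactonisation of 8 (I2, NaHCO3, MeCN), again an anti addition, should give (5E)-5-(iodomethylidene)-3-methylfuran-2(5H)-one F1. Compound 9 is converted with HBr and ethane-1,2-diol into racemic 2-(2-bromopropyl)-1,3-dioxolane F2, and zinc insertion (Zn dust, LiCl, THF) gives bromo[1-(1,3-dioxolan-2-yl)propan-2-yl]zinc F3. Negishi coupling of the secondary alkylzinc with the alkenyl iodide (PdCl2(dppf), THF), with retention at the alkene, gives racemic (5E)-5-[3-(1,3-dioxolan-2-yl)-2-methylpropylidene]-3-methylfuran-2(5H)-one F4. Mild acid hydrolysis of the acetal (aqueous formic acid, rt) gives racemic 3-methyl-4-[(2E)-4-methyl-5-oxofuran-2(5H)-ylidene]butanal F5. Preparative chromatography on a chiral stationary phase separates this into 10 and (3R)-3-methyl-4-[(2E)-4-methyl-5-oxofuran-2(5H)-ylidene]butanal F6, which is discarded.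

2. Step 12. Regio-equilibration of the hydrozirconation may stay incomplete for a methyl alkyne whose other substituent is an unbranched chain, which would carry a regioisomeric diene into the product, and hydride left over may reduce 11. The fallback sets out from 18 and 10 and comes back at 23; it fixes the C10 methyl by construction. Negishi coupling of 18 with commercial [2-(1,3-dioxolan-2-yl)ethyl]zinc bromide (Pd(OAc)2, SPhos, THF) gives 2-{2-[5-(furan-3-ylmethyl)furan-3-yl]ethyl}-1,3-dioxolane F7. Hydrolysis (pyridinium tosylate, wet acetone) gives 3-[5-(furan-3-ylmethyl)furan-3-yl]propanal F8, and Ramirez dibromo-olefination (CBr4, PPh3, CH2Cl2, 0 °C) gives 4-(4,4-dibromobut-3-en-1-yl)-2-(furan-3-ylmethyl)furan F9. Aldehyde 10 is converted by chromium-mediated stannyl olefination (CrCl2, Bu3SnCHBr2, LiI, THF/DMF) into (5E)-3-methyl-5-[(2S,4E)-2-methyl-5-(tributylstannyl)pent-4-en-1-ylidene]furan-2(5H)-one F10. Stille coupling of the two (Pd2(dba)3, tri(2-furyl)phosphine, toluene) should take place selectively at the bromine trans to the alkyl chain and give (5E)-5-[(2S,4E,6Z)-6-bromo-9-[5-(furan-3-ylmethyl)furan-3-yl]-2-methylnona-4,6-dien-1-ylidene]-3-methylfuran-2(5H)-one F11. Negishi methylation of the remaining C–Br bond (Me2Zn, Pd(P(t-Bu)3)2, THF), which is stereoretentive with this catalyst, then gives 23.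

3. Step 10. The furfuryl cation may alkylate a second furan ring or open the ring faster than it is reduced, giving oligomers. The fallback sets out from 15 and comes back at 18; it forms the CH2 bridge without a cation. Condensation of 15 with 4-methylbenzenesulfonohydrazide (MeOH, rt) gives N'-[(E)-(4-bromofuran-2-yl)methylidene]-4-methylbenzenesulfonohydrazide F12. Metal-free reductive coupling of this tosylhydrazone with furan-3-ylboronic acid (K2CO3, 1,4-dioxane, 110 °C) forms the bridge with loss of nitrogen and sulfinate, and the C–Br bond should survive because no palladium is present.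

**Further compounds**

F1 | step 6 | (5E)-5-(iodomethylidene)-3-methylfuran-2(5H)-one | CC1=C/C(=C\I)OC1=O
F2 | step 6 | 2-(2-bromopropyl)-1,3-dioxolane (racemic) | CC(Br)CC1OCCO1
F3 | step 6 | bromo[1-(1,3-dioxolan-2-yl)propan-2-yl]zinc (racemic) | CC([Zn]Br)CC1OCCO1
F4 | step 6 | (5E)-5-[3-(1,3-dioxolan-2-yl)-2-methylpropylidene]-3-methylfuran-2(5H)-one (racemic) | CC1=C/C(=C\C(C)CC2OCCO2)OC1=O
F5 | step 6 | 3-methyl-4-[(2E)-4-methyl-5-oxofuran-2(5H)-ylidene]butanal (racemic) | CC1=C/C(=C\C(C)CC=O)OC1=O
F6 | step 6 | (3R)-3-methyl-4-[(2E)-4-methyl-5-oxofuran-2(5H)-ylidene]butanal | CC1=C/C(=C\[C@H](C)CC=O)OC1=O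
F7 | step 12 | 2-{2-[5-(furan-3-ylmethyl)furan-3-yl]ethyl}-1,3-dioxolane | C1COC(CCc2coc(Cc3ccoc3)c2)O1
F8 | step 12 | 3-[5-(furan-3-ylmethyl)furan-3-yl]propanal | O=CCCc1coc(Cc2ccoc2)c1
F9 | step 12 | 4-(4,4-dibromobut-3-en-1-yl)-2-(furan-3-ylmethyl)furan | BrC(Br)=CCCc1coc(Cc2ccoc2)c1
F10 | step 12 | (5E)-3-methyl-5-[(2S,4E)-2-methyl-5-(tributylstannyl)pent-4-en-1-ylidene]furan-2(5H)-one | CC1=C/C(=C\[C@@H](C)C/C=C/[Sn](CCCC)(CCCC)CCCC)OC1=O
F11 | step 12 | (5E)-5-[(2S,4E,6Z)-6-bromo-9-[5-(furan-3-ylmethyl)furan-3-yl]-2-methylnona-4,6-dien-1-ylidene]-3-methylfuran-2(5H)-one | CC1=C/C(=C\[C@@H](C)C/C=C/C(Br)=C/CCc2coc(Cc3ccoc3)c2)OC1=O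
F12 | step 10 | N'-[(E)-(4-bromofuran-2-yl)methylidene]-4-methylbenzenesulfonohydrazide | Cc1ccc(cc1)S(=O)(=O)N/N=C/c1cc(Br)co1
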